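Plan (ring numbered as in the acid: C1 carries CO2H, C4=C5 is the Z-alkene, C9 carries the methyl group, C12 the dienyl group)
- Cuts: first the C12–alkenyl bond (back to a C12 boronic ester), then the ring at C10–C11 together with C12–C13, which takes out C11–C12 as a vinyl unit and leaves one chain with an iodide at C10 and a boronate at C13. The chain is cut at C1–C2, at C2–C3/C4=C5 and at C6–C7.
- Enabling feature: C12 is a CH flanked by two ring CH2 groups (C11, C13) and carries a 1,1-disubstituted alkenyl group. This is the pattern alkyl–CH(B)–CH2–alkyl left by a 1,2-shift on a vinylboron ate complex, with boron standing in for the alkenyl group.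
- Forward: C6–C10 from a chiral bromide and ethylene oxide; C2–C5 by carbocupration of propyne and a second ethylene oxide; C1, C13 and C14 by allylic alkylation, then hydroboration. The 14-membered ring (the only ring) is then closed, the side chain is put on C12 by Zweifel olefination, and C1′ is oxidised to the acid.
- Stereochemistry: C9 from (S)-3-bromo-2-methylpropan-1-ol; 4Z from syn-carbocupration; C1 from a Cu/Taniaphos SN2′ alkylation; C12 from the chiral Ni catalyst in the ring closure, carried through the stereoretentive Zweifel step.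

Key step: step 11

Assumption: in the two catalyst-controlled steps (7 and 11) the ligand enantiomer that delivers the drawn configuration is used; both enantiomers of each ligand are available.

Step 1
Reactants: 1 (S)-3-bromo-2-methylpropan-1-ol
Product: 2 (S)-(3-bromo-2-methylpropoxy)(tert-butyl)dimethylsilane
Conditions: TBSCl, imidazole, CH2Cl2, 0 °C → rt
Reagents that add atoms: tert-butyldimethylsilyl chloride, CC(C)(C)[Si](C)(C)Cl
Why: Imidazole-promoted silylation of the primary alcohol; the C9 stereocentre (chiral pool) is not touched.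

Step 2
Reactants: 2 (S)-(3-bromo-2-methylpropoxy)(tert-butyl)dimethylsilane
Product: 4 (4R)-5-[(tert-butyldimethylsilyl)oxy]-4-methylpentan-1-ol, via Grignard reagent 3 (not isolated)
Conditions: Mg, THF, reflux; CuI (10 mol%), ethylene oxide, −30 → 0 °C; H2O
Reagents that add atoms: ethylene oxide, C1CO1
Why: Copper-catalysed opening of ethylene oxide by the primary Grignard reagent adds C6 and C7 as a two-carbon alcohol; the stereocentre is β to magnesium and not epimerisable.

Step 3
Reactants: 4 (4R)-5-[(tert-butyldimethylsilyl)oxy]-4-methylpentan-1-ol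
Product: 5 {[(2R)-5-bromo-2-methylpentyl]oxy}(tert-butyl)dimethylsilane
Conditions: CBr4, PPh3, CH2Cl2, 0 °C
Reagents that add atoms: tetrabromomethane, BrC(Br)(Br)Br
Why: Appel reaction (SN2 at a primary carbon) under neutral conditions that leave the silyl ether intact.

Step 4
Reactants: 5 {[(2R)-5-bromo-2-methylpentyl]oxy}(tert-butyl)dimethylsilane
Product: 8 (3Z,8R)-9-[(tert-butyldimethylsilyl)oxy]-4,8-dimethylnon-3-en-1-ol, via Grignard reagent 6 (not isolated), via alkenylcopper 7 (not isolated)
Conditions: Mg, Et2O; CuBr·SMe2 (1.0 equiv), Et2O/Me2S, −45 °C; propyne, −25 °C; pre-formed 1-lithiopent-1-yne, HMPA, ethylene oxide, −78 °C → rt; H2O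
Reagents that add atoms: propyne, CC#C; ethylene oxide, C1CO1
Why: Normant-type carbocupration, in which the alkylcopper adds syn to propyne with copper on the terminal carbon, followed by epoxide opening by the derived cuprate with retention, so that C3 ends up cis to C6 and the 4Z geometry is fixed.

Step 5
Reactants: 8 (3Z,8R)-9-[(tert-butyldimethylsilyl)oxy]-4,8-dimethylnon-3-en-1-ol
Product: 9 {[(2R,6Z)-9-bromo-2,6-dimethylnon-6-en-1-yl]oxy}(tert-butyl)dimethylsilane
Conditions: CBr4, PPh3, CH2Cl2, 0 °C
Reagents that add atoms: tetrabromomethane, BrC(Br)(Br)Br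
Why: Appel reaction at the primary homoallylic alcohol; no allylic position is involved, so the Z-alkene is not at risk.

Step 6
Reactants: 10 (E)-1,4-dibromobut-2-ene; 11 (4-methoxyphenyl)methanol
Product: 12 1-({[(2E)-4-bromobut-2-en-1-yl]oxy}methyl)-4-methoxybenzene
Conditions: NaH, THF, 0 °C; then 10 (3 equiv), 0 °C → rt
Reagents that add atoms: none
Why: Williamson etherification; a threefold excess of the symmetrical dibromide limits the reaction to mono-substitution.

Step 7
Reactants: 9 {[(2R,6Z)-9-bromo-2,6-dimethylnon-6-en-1-yl]oxy}(tert-butyl)dimethylsilane; 12 1-({[(2E)-4-bromobut-2-en-1-yl]oxy}methyl)-4-methoxybenzene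
Product: 14 tert-butyl({(2R,6Z,10R)-10-{[(4-methoxyphenyl)methoxy]methyl}-2,6-dimethyldodeca-6,11-dien-1-yl}oxy)dimethylsilane, via Grignard reagent 13 (not isolated)
Conditions: Mg, Et2O, rt; slow addition to 12, CuBr·SMe2 (3 mol%), Taniaphos (3.5 mol%), CH2Cl2, −75 °C
Reagents that add atoms: none
Why: Copper-catalysed asymmetric allylic alkylation (SN2′) of the Grignard reagent, in which the Cu–Taniaphos complex delivers the alkyl group to the γ-carbon of the allylic bromide to give the branched ether and sets C1 under catalyst control.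

Step 8
Reactants: 14 tert-butyl({(2R,6Z,10R)-10-{[(4-methoxyphenyl)methoxy]methyl}-2,6-dimethyldodeca-6,11-dien-1-yl}oxy)dimethylsilane
Product: 15 2-[(3S,6Z,11R)-12-[(tert-butyldimethylsilyl)oxy]-3-{[(4-methoxyphenyl)methoxy]methyl}-7,11-dimethyldodec-6-en-1-yl]-4,4,5,5-tetramethyl-1,3,2-dioxaborolane
Conditions: HBpin (1.2 equiv), [Ir(cod)Cl]2 (1.5 mol%), dppm (3 mol%), CH2Cl2, rt
Reagents that add atoms: pinacolborane, [H]B1OC(C)(C)C(C)(C)O1
Why: Iridium-catalysed anti-Markovnikov hydroboration with pinacolborane, which is selective for the monosubstituted alkene over the trisubstituted C4=C5 alkene and puts boron on C13.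

Step 9
Reactants: 15 2-[(3S,6Z,11R)-12-[(tert-butyldimethylsilyl)oxy]-3-{[(4-methoxyphenyl)methoxy]methyl}-7,11-dimethyldodec-6-en-1-yl]-4,4,5,5-tetramethyl-1,3,2-dioxaborolane
Product: 16 (2R,6Z,10S)-10-{[(4-methoxyphenyl)methoxy]methyl}-2,6-dimethyl-12-(4,4,5,5-tetramethyl-1,3,2-dioxaborolan-2-yl)dodec-6-en-1-ol
Conditions: PPTS (0.2 equiv), MeOH, 40 °C
Reagents that add atoms: none
Why: Acid-catalysed methanolysis of the primary TBS ether; the PMB ether and the pinacol boronate are stable to PPTS.

Step 10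
Reactants: 16 (2R,6Z,10S)-10-{[(4-methoxyphenyl)methoxy]methyl}-2,6-dimethyl-12-(4,4,5,5-tetramethyl-1,3,2-dioxaborolan-2-yl)dodec-6-en-1-ol
Product: 17 2-[(3S,6Z,11R)-12-iodo-3-{[(4-methoxyphenyl)methoxy]methyl}-7,11-dimethyldodec-6-en-1-yl]-4,4,5,5-tetramethyl-1,3,2-dioxaborolane
Conditions: I2, PPh3, imidazole, CH2Cl2, 0 °C → rt
Reagents that add atoms: iodine, II
Why: Appel-type iodination (Garegg–Samuelsson conditions), an SN2 reaction at the primary C10 that affects neither the C9 stereocentre nor the boronate.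

Step 11
Reactants: 17 2-[(3S,6Z,11R)-12-iodo-3-{[(4-methoxyphenyl)methoxy]methyl}-7,11-dimethyldodec-6-en-1-yl]-4,4,5,5-tetramethyl-1,3,2-dioxaborolane
Product: 19 2-[(1R,4S,7Z,12R)-4-{[(4-methoxyphenyl)methoxy]methyl}-8,12-dimethylcyclotetradec-7-en-1-yl]-4,4,5,5-tetramethyl-1,3,2-dioxaborolane, via vinyl borate 18 (not isolated)
Conditions: vinyllithium (1.05 equiv, stock solution), THF, −78 → 0 °C; then syringe-pump addition to NiBr2·glyme (15 mol%), chiral Ph-Pybox (18 mol%), THF/DMSO, 25–40 °C, final concentration ≤ 2 mM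
Reagents that add atoms: vinyllithium, [Li]C=C
Why: Proposed new method: vinyllithium adds to the C13 pinacol boronate to give the four-coordinate vinyl borate 18, whose electron-rich C11=C12 bond is the only nucleophilic alkene in the molecule; the chiral Pybox–Ni catalyst activates the C10–I bond (halogen abstraction and radical capture) to a C10–Ni species, binds the vinyl π-bond and triggers an anti 1,2-metallate shift of C13 from boron to C12, and C(sp3)–C(sp3) reductive elimination then joins C10 to C11. The closest known reaction type is the intermolecular nickel-catalysed enantioselective conjunctive cross-coupling of vinylboron ate complexes with alkyl iodides; what is new is that the borate and the iodide are the two ends of one chain. Counted on the borate, C10 attacks the terminal vinyl carbon C11 while C12 and boron lie inside the forming ring, a 15-endo-trig closure; the 1,2-shift of C13 from boron to C12 excises boron, so the ring that results is the 14-membered carbocycle with the boronic ester exocyclic on C12. The C12 stereocentre is set by the face of the vinyl group that the chiral nickel complex binds (catalyst control, the C1 and C9 stereocentres being remote), and it is formed as a configurationally stable secondary boronic ester. The step needs cyclisation over oligomerisation, which slow addition of 18 to the catalyst at high dilution should secure, and it needs C10 to react only at the borate alkene, which the far higher nucleophilicity of the ate complex over the trisubstituted C4=C5 alkene should secure. Migration of the primary C13 alkyl group in preference to a pinacol oxygen is the normal selectivity of such borates.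

Step 12
Reactants: 20 6-methylhept-5-en-2-one; 21 2,4,6-tri(propan-2-yl)benzenesulfonohydrazide
Product: 22 N′-(6-methylhept-5-en-2-ylidene)-2,4,6-tri(propan-2-yl)benzenesulfonohydrazide
Conditions: MeOH, HCl (cat.), rt
Reagents that add atoms: none
Why: Acid-catalysed condensation of the methyl ketone with the sulfonyl hydrazide.

Step 13
Reactants: 19 2-[(1R,4S,7Z,12R)-4-{[(4-methoxyphenyl)methoxy]methyl}-8,12-dimethylcyclotetradec-7-en-1-yl]-4,4,5,5-tetramethyl-1,3,2-dioxaborolane; 22 N′-(6-methylhept-5-en-2-ylidene)-2,4,6-tri(propan-2-yl)benzenesulfonohydrazide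
Product: 26 1-({[(1R,4Z,9R,12R)-5,9-dimethyl-12-(6-methylhepta-1,5-dien-2-yl)cyclotetradec-4-en-1-yl]methoxy}methyl)-4-methoxybenzene, via alkenyllithium 23 (not isolated), via alkenyl borate 24 (not isolated), via β-iodo boronate 25 (not isolated)
Conditions: 22 (1.6 equiv), n-BuLi (3.2 equiv), THF, −78 → 0 °C; then 19, THF, −78 °C; I2, THF/MeOH, −78 °C; NaOMe, MeOH, −78 °C → rt; aq. Na2S2O3
Reagents that add atoms: none
Why: The Shapiro reaction of 22 gives the 2-lithio-1-alkene regioselectively from the methyl side, and Zweifel olefination (borate formation, iodine-induced 1,2-migration of C12 with retention, anti elimination of boron and iodine) replaces boron by the 1,1-disubstituted alkenyl group without change of configuration at C12.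

Step 14
Reactants: 26 1-({[(1R,4Z,9R,12R)-5,9-dimethyl-12-(6-methylhepta-1,5-dien-2-yl)cyclotetradec-4-en-1-yl]methoxy}methyl)-4-methoxybenzene
Product: 27 [(1R,4Z,9R,12R)-5,9-dimethyl-12-(6-methylhepta-1,5-dien-2-yl)cyclotetradec-4-en-1-yl]methanol
Conditions: DDQ (1.3 equiv), CH2Cl2/pH 7 buffer, 0 °C
Reagents that add atoms: none
Why: Oxidative cleavage of the PMB ether by DDQ through the benzylic cation, which leaves the three unactivated alkenes untouched.

Step 15
Reactants: 27 [(1R,4Z,9R,12R)-5,9-dimethyl-12-(6-methylhepta-1,5-dien-2-yl)cyclotetradec-4-en-1-yl]methanol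
Product: 29 (1R,4Z,9R,12R)-5,9-dimethyl-12-(6-methylhepta-1,5-dien-2-yl)cyclotetradec-4-ene-1-carboxylic acid, via aldehyde 28 (not isolated)
Conditions: TEMPO (0.2 equiv), PhI(OAc)2 (2.5 equiv), MeCN/H2O, rt
Reagents that add atoms: water, O
Why: Oxoammonium (TEMPO/PhI(OAc)2) oxidation of the primary alcohol through the aldehyde hydrate to the acid under non-basic conditions, so that C1 should not epimerise and the alkenes are not attacked.

Compound list
1 | (S)-3-bromo-2-methylpropan-1-ol | OC[C@H](C)CBr | starting material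
2 | (S)-(3-bromo-2-methylpropoxy)(tert-butyl)dimethylsilane | CC(C)(C)[Si](C)(C)OC[C@H](C)CBr | intermediate
3 | {(2S)-3-[(tert-butyldimethylsilyl)oxy]-2-methylpropyl}magnesium bromide | CC(C)(C)[Si](C)(C)OC[C@H](C)C[Mg]Br | intermediate
4 | (4R)-5-[(tert-butyldimethylsilyl)oxy]-4-methylpentan-1-ol | CC(C)(C)[Si](C)(C)OC[C@H](C)CCCO | intermediate
5 | {[(2R)-5-bromo-2-methylpentyl]oxy}(tert-butyl)dimethylsilane | CC(C)(C)[Si](C)(C)OC[C@H](C)CCCBr | intermediate
6 | {(4R)-5-[(tert-butyldimethylsilyl)oxy]-4-methylpentyl}magnesium bromide | CC(C)(C)[Si](C)(C)OC[C@H](C)CCC[Mg]Br | intermediate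
7 | [(1Z,6R)-7-[(tert-butyldimethylsilyl)oxy]-2,6-dimethylhept-1-en-1-yl]copper | CC(C)(C)[Si](C)(C)OC[C@H](C)CCC/C(C)=C\[Cu] | intermediate
8 | (3Z,8R)-9-[(tert-butyldimethylsilyl)oxy]-4,8-dimethylnon-3-en-1-ol | CC(C)(C)[Si](C)(C)OC[C@H](C)CCC/C(C)=C\CCO | intermediate
9 | {[(2R,6Z)-9-bromo-2,6-dimethylnon-6-en-1-yl]oxy}(tert-butyl)dimethylsilane | CC(C)(C)[Si](C)(C)OC[C@H](C)CCC/C(C)=C\CCBr | intermediate
10 | (E)-1,4-dibromobut-2-ene | BrC/C=C/CBr | starting material
11 | (4-methoxyphenyl)methanol | COc1ccc(CO)cc1 | starting material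
12 | 1-({[(2E)-4-bromobut-2-en-1-yl]oxy}methyl)-4-methoxybenzene | COc1ccc(COC/C=C/CBr)cc1 | intermediate
13 | {(3Z,8R)-9-[(tert-butyldimethylsilyl)oxy]-4,8-dimethylnon-3-en-1-yl}magnesium bromide | CC(C)(C)[Si](C)(C)OC[C@H](C)CCC/C(C)=C\CC[Mg]Br | intermediate
14 | tert-butyl({(2R,6Z,10R)-10-{[(4-methoxyphenyl)methoxy]methyl}-2,6-dimethyldodeca-6,11-dien-1-yl}oxy)dimethylsilane | CC(C)(C)[Si](C)(C)OC[C@H](C)CCC/C(C)=C\CC[C@@H](COCc1ccc(OC)cc1)C=C | intermediate
15 | 2-[(3S,6Z,11R)-12-[(tert-butyldimethylsilyl)oxy]-3-{[(4-methoxyphenyl)methoxy]methyl}-7,11-dimethyldodec-6-en-1-yl]-4,4,5,5-tetramethyl-1,3,2-dioxaborolane | CC(C)(C)[Si](C)(C)OC[C@H](C)CCC/C(C)=C\CC[C@@H](COCc1ccc(OC)cc1)CCB1OC(C)(C)C(C)(C)O1 | intermediate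
16 | (2R,6Z,10S)-10-{[(4-methoxyphenyl)methoxy]methyl}-2,6-dimethyl-12-(4,4,5,5-tetramethyl-1,3,2-dioxaborolan-2-yl)dodec-6-en-1-ol | OC[C@H](C)CCC/C(C)=C\CC[C@@H](COCc1ccc(OC)cc1)CCB1OC(C)(C)C(C)(C)O1 | intermediate
17 | 2-[(3S,6Z,11R)-12-iodo-3-{[(4-methoxyphenyl)methoxy]methyl}-7,11-dimethyldodec-6-en-1-yl]-4,4,5,5-tetramethyl-1,3,2-dioxaborolane | IC[C@H](C)CCC/C(C)=C\CC[C@@H](COCc1ccc(OC)cc1)CCB1OC(C)(C)C(C)(C)O1 | intermediate
18 | lithium ethenyl(pinacolato)borate of 17 (boron carries the C13 chain, a vinyl group and the pinacolate) | IC[C@H](C)CCC/C(C)=C\CC[C@@H](COCc1ccc(OC)cc1)CC[B-]1(C=C)OC(C)(C)C(C)(C)O1.[Li+] | intermediate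
19 | 2-[(1R,4S,7Z,12R)-4-{[(4-methoxyphenyl)methoxy]methyl}-8,12-dimethylcyclotetradec-7-en-1-yl]-4,4,5,5-tetramethyl-1,3,2-dioxaborolane (boron on C12 of the acid numbering) | CC1(C)OB(OC1(C)C)[C@@H]1CC[C@H](C)CCC/C(C)=C\CC[C@@H](COCc2ccc(OC)cc2)CC1 | intermediate
20 | 6-methylhept-5-en-2-one | CC(=O)CCC=C(C)C | starting material
21 | 2,4,6-tri(propan-2-yl)benzenesulfonohydrazide | CC(C)c1cc(C(C)C)c(S(=O)(=O)NN)c(C(C)C)c1 | starting material
22 | N′-(6-methylhept-5-en-2-ylidene)-2,4,6-tri(propan-2-yl)benzenesulfonohydrazide | CC(CCC=C(C)C)=NNS(=O)(=O)c1c(C(C)C)cc(C(C)C)cc1C(C)C | intermediate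
23 | (6-methylhepta-1,5-dien-2-yl)lithium | [Li]C(=C)CCC=C(C)C | intermediate
24 | lithium borate from 19 and 23 (boron carries the pinacolate, ring carbon C12 and the 6-methylhepta-1,5-dien-2-yl group) | [Li+].C=C(CCC=C(C)C)[B-]1(OC(C)(C)C(C)(C)O1)[C@@H]1CC[C@H](C)CCC/C(C)=C\CC[C@@H](COCc2ccc(OC)cc2)CC1 | intermediate
25 | β-iodo boronic ester: pinacol boronate of the 1-iodo-6-methylhept-5-en-2-yl group whose C2 also carries ring carbon C12 (ring stereocentres as in 26; the transient boron-bearing carbon is not specified) | ICC(CCC=C(C)C)(B1OC(C)(C)C(C)(C)O1)[C@@H]1CC[C@H](C)CCC/C(C)=C\CC[C@@H](COCc2ccc(OC)cc2)CC1 | intermediate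
26 | 1-({[(1R,4Z,9R,12R)-5,9-dimethyl-12-(6-methylhepta-1,5-dien-2-yl)cyclotetradec-4-en-1-yl]methoxy}methyl)-4-methoxybenzene | C=C(CCC=C(C)C)[C@@H]1CC[C@H](C)CCC/C(C)=C\CC[C@@H](COCc2ccc(OC)cc2)CC1 | intermediate
27 | [(1R,4Z,9R,12R)-5,9-dimethyl-12-(6-methylhepta-1,5-dien-2-yl)cyclotetradec-4-en-1-yl]methanol | C=C(CCC=C(C)C)[C@@H]1CC[C@H](C)CCC/C(C)=C\CC[C@@H](CO)CC1 | intermediate
28 | (1R,4Z,9R,12R)-5,9-dimethyl-12-(6-methylhepta-1,5-dien-2-yl)cyclotetradec-4-ene-1-carbaldehyde | C=C(CCC=C(C)C)[C@@H]1CC[C@H](C)CCC/C(C)=C\CC[C@@H](C=O)CC1 | intermediate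
29 | (1R,4Z,9R,12R)-5,9-dimethyl-12-(6-methylhepta-1,5-dien-2-yl)cyclotetradec-4-ene-1-carboxylic acid | C=C(CCC=C(C)C)[C@@H]1CC[C@H](C)CCC/C(C)=C\CC[C@@H](C(=O)O)CC1 | target

Step count: 15 steps in total; longest linear sequence 13 steps (steps 1–5, 7–11, 13–15).

Steps most likely to fail

1. Step 11 (macrocyclic conjunctive coupling). The borate may oligomerise instead of cyclising, the C10–Ni species may lose a β-hydride or be reduced, a free C10 radical may add to the C4=C5 alkene, and facial control at C12 may be poor if a radical pathway outside the nickel coordination sphere takes over. The fallback uses known radical chemistry, sets out from 14 and comes back at 26. Alkylation of the dianion of dimethyl (2-oxopropyl)phosphonate with prenyl bromide gives dimethyl (6-methyl-2-oxohept-5-en-1-yl)phosphonate F1. Hydroboration–oxidation of the vinyl group of 14 (9-BBN; NaOH/H2O2) gives the primary C13 alcohol F2, and Appel iodination gives the primary C13 iodide F3. The iodide alkylates the sodium enolate of the phosphonate to give the α-alkylated β-ketophosphonate F4. Horner–Wadsworth–Emmons reaction with aqueous formaldehyde and K2CO3 gives the silyl-protected α-methylene ketone F5. Desilylation with PPTS/MeOH gives the enone alcohol F6, and iodination gives the iodo enone F7. A tin hydride 14-endo radical macrocyclisation (Bu3SnH, AIBN, benzene, 80 °C, syringe pump, 3 mM) then closes the same C10–C11 bond to the macrocyclic ketone F8. C12 is then not under catalyst control, so the ketone would be equilibrated with DBU and the (12R)-epimer separated. Wittig methylenation (Ph3P=CH2, low temperature) returns to 26.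

2. Step 13 (Zweifel olefination). Ate-complex formation between the hindered macrocyclic secondary boronate and the α-branched alkenyllithium may be slow, and the Shapiro lithiation may be incomplete, so that unreacted boronate is carried into the iodination. The fallback sets out from 19 and comes back at 26. Matteson homologation with LiCHCl2/ZnCl2 gives the α-chloro boronate F9. Displacement with (4-methylpent-3-en-1-yl)magnesium bromide gives the homologated secondary boronate F10; both 1,2-shifts retain the configuration of C12. Oxidation with NaBO3 gives the secondary alcohol F11, Dess–Martin oxidation gives the macrocyclic ketone F8, and methylenation as above returns to 26.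

3. Step 4 (carbocupration and epoxide opening in one flask). Addition to propyne may be incomplete and the alkenylcopper may open ethylene oxide too slowly, so that protonation to the simple alkene competes. The fallback sets out from 5 and comes back at 8. The alkenylcopper 7 is instead quenched with iodine to tert-butyl{[(2R,6Z)-7-iodo-2,6-dimethylhept-6-en-1-yl]oxy}dimethylsilane F12, which is isolated. Iodine–lithium exchange (t-BuLi, Et2O, −78 °C) and opening of ethylene oxide by the alkenyllithium (BF3·OEt2) then give 8 with the geometry retained.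

Further compounds
F1 | step 11 | dimethyl (6-methyl-2-oxohept-5-en-1-yl)phosphonate | COP(=O)(OC)CC(=O)CCC=C(C)C
F2 | step 11 | primary C13 alcohol from hydroboration–oxidation of 14 | CC(C)(C)[Si](C)(C)OC[C@H](C)CCC/C(C)=C\CC[C@@H](COCc1ccc(OC)cc1)CCO
F3 | step 11 | primary C13 iodide from F2 | CC(C)(C)[Si](C)(C)OC[C@H](C)CCC/C(C)=C\CC[C@@H](COCc1ccc(OC)cc1)CCI
F4 | step 11 | β-ketophosphonate F1 alkylated at its α-carbon (C12) by F3 | CC(C)(C)[Si](C)(C)OC[C@H](C)CCC/C(C)=C\CC[C@@H](COCc1ccc(OC)cc1)CCC(C(=O)CCC=C(C)C)P(=O)(OC)OC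
F5 | step 11 | α-methylene ketone (C11=C12 enone) with the TBS ether at C10 | CC(C)(C)[Si](C)(C)OC[C@H](C)CCC/C(C)=C\CC[C@@H](COCc1ccc(OC)cc1)CCC(=C)C(=O)CCC=C(C)C
F6 | step 11 | α-methylene ketone with the free C10 alcohol | OC[C@H](C)CCC/C(C)=C\CC[C@@H](COCc1ccc(OC)cc1)CCC(=C)C(=O)CCC=C(C)C
F7 | step 11 | α-methylene ketone with the C10 iodide | IC[C@H](C)CCC/C(C)=C\CC[C@@H](COCc1ccc(OC)cc1)CCC(=C)C(=O)CCC=C(C)C
F8 | step 11 | macrocyclic ketone: 5-methylhex-4-enoyl group on C12 of the 14-membered ring, (12R)-epimer, PMB ether at C1′ | O=C(CCC=C(C)C)[C@@H]1CC[C@H](C)CCC/C(C)=C\CC[C@@H](COCc2ccc(OC)cc2)CC1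
F9 | step 13 | α-chloro boronate from Matteson homologation of 19 (chloro(boryl)methyl group on C12) | ClC(B1OC(C)(C)C(C)(C)O1)[C@@H]1CC[C@H](C)CCC/C(C)=C\CC[C@@H](COCc2ccc(OC)cc2)CC1
F10 | step 13 | homologated boronate: 1-boryl-5-methylhex-4-en-1-yl group on C12 | CC(C)=CCCC(B1OC(C)(C)C(C)(C)O1)[C@@H]1CC[C@H](C)CCC/C(C)=C\CC[C@@H](COCc2ccc(OC)cc2)CC1
F11 | step 13 | secondary alcohol: 1-hydroxy-5-methylhex-4-en-1-yl group on C12 | CC(C)=CCCC(O)[C@@H]1CC[C@H](C)CCC/C(C)=C\CC[C@@H](COCc2ccc(OC)cc2)CC1
F12 | step 4 | tert-butyl{[(2R,6Z)-7-iodo-2,6-dimethylhept-6-en-1-yl]oxy}dimethylsilane | CC(C)(C)[Si](C)(C)OC[C@H](C)CCC/C(C)=C\I
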